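The cyclohexene ring (C1–C6) is disconnected at C1–C2. Its C7–C1–C2–C3=C4 array is a γ,δ-unsaturated acid, and the C5 oxygen stands cis-1,3 to C7. Together they are the retron of an Ireland–Claisen rearrangement run across a δ-lactone whose ester oxygen sits on C4 beside a C3=C2 vinyl group. In one operation the [3,3] shift closes the carbocycle, places the C3=C4 alkene, releases the C7 acid and relays the C4 configuration to C1. The precursor is a (5S,6S)-5-silyloxy-6-(silyloxymethyl)-6-vinyl δ-valerolactone built from the L-glutamic-acid lactone acid. Allylation, methylenation and cross-metathesis then add C8–C13, and both isobutyrates are attached together.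

Key step: step 7

Remark (numbering): the ring is C1 (CH bearing the side chain), C2H2, C3H=C4, C5H(O), C6H2. The side chain is C7(=C15H2)–C8H2–C9H=C10H–C11(C13H3)(OH)–C12H2O, and C14 is the oxymethyl carbon on C4. TBS = tert-butyldimethylsilyl.

Assumption: every compound marked "starting material" in the list is taken as purchasable.

Step 1
Reactants: 1 (S)-5-oxotetrahydrofuran-2-carboxylic acid; 2 oxalyl chloride
Product: 3 (S)-5-oxotetrahydrofuran-2-carbonyl chloride
Conditions: (COCl)2, DMF (cat.), CH2Cl2, 0 °C → rt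
Reagents that add atoms: oxalyl chloride (2), O=C(Cl)C(=O)Cl
Why: DMF-catalysed (Vilsmeier-type) conversion of an acid into its chloride; the lactone is inert and, with no base present, the C5–H is not at risk.

Step 2
Reactants: 3 (S)-5-oxotetrahydrofuran-2-carbonyl chloride; 4 tris(trimethylsilyloxy)ethylene
Product: 6 (S)-5-(2-hydroxyacetyl)dihydrofuran-2(3H)-one, via silylated keto ester 5 (not isolated)
Conditions: 4 (neat), 90 °C; then THF–0.5 M aq. HCl, rt → 50 °C
Reagents that add atoms: tris(trimethylsilyloxy)ethylene (4), C[Si](C)(C)OC=C(O[Si](C)(C)C)O[Si](C)(C)C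
Why: The acid chloride C-acylates the electron-rich ketene bis(silyl) acetal (Mukaiyama-type acylation), and mild aqueous acid strips the silyl groups from 5 so that the α-hydroxy-β-keto acid decarboxylates to the hydroxymethyl ketone, a known diazomethane-free RCOCl → RCOCH2OH homologation; holding the decarboxylation at or below 50 °C keeps acid-catalysed enolisation toward C5 in check.

Step 3
Reactants: 6 (S)-5-(2-hydroxyacetyl)dihydrofuran-2(3H)-one; 7 tert-butyldimethylsilyl chloride
Product: 8 (S)-5-[2-(TBSO)acetyl]dihydrofuran-2(3H)-one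
Conditions: TBSCl, imidazole, CH2Cl2, 0 °C
Reagents that add atoms: tert-butyldimethylsilyl chloride (7), CC(C)(C)[Si](C)(C)Cl
Why: Imidazole-promoted silylation of the only hydroxyl group; the poorly donating silyl ether also denies magnesium a chelation site in the next step.

Step 4
Reactants: 8 (S)-5-[2-(TBSO)acetyl]dihydrofuran-2(3H)-one; 9 vinylmagnesium bromide
Product: 10 (5S)-5-[(2S)-1-(TBSO)-2-hydroxybut-3-en-2-yl]dihydrofuran-2(3H)-one
Conditions: CH2=CHMgBr, THF, −78 °C; aq. NH4Cl quench at −78 °C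
Reagents that add atoms: vinylmagnesium bromide (9), C=C[Mg]Br
Why: Chemoselective Grignard 1,2-addition to the doubly α-oxygenated ketone, which is far more electrophilic than the lactone at −78 °C; neither the acyloxy oxygen on C5 nor the silyl ether chelates magnesium, so the polar Felkin–Anh (equally the Cornforth) transition state should operate, with vinyl entering anti to the C5–O bond past C5–H, which sets C4 as S (C4–OH and C5–O anti when C6–C5–C4–C3 is drawn as a zigzag).

Step 5
Reactants: 10 (5S)-5-[(2S)-1-(TBSO)-2-hydroxybut-3-en-2-yl]dihydrofuran-2(3H)-one; 11 lithium hydroxide; 12 tert-butyldimethylsilyl trifluoromethanesulfonate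
Product: 15 (4S,5S)-4-(TBSO)-5-hydroxy-5-[(TBSO)methyl]hept-6-enoic acid, via lithium dihydroxy carboxylate 13 (not isolated), via trisilylated ester 14 (not isolated)
Conditions: LiOH, THF–H2O, 0 °C → rt, evaporate, toluene azeotrope; TBSOTf, 2,6-lutidine, CH2Cl2, −78 → −30 °C; K2CO3, MeOH–THF–H2O, rt; cold 0.5 M HCl to pH 4–5
Reagents that add atoms: lithium hydroxide (11), [Li+].[OH-]; tert-butyldimethylsilyl trifluoromethanesulfonate (12), CC(C)(C)[Si](C)(C)OS(=O)(=O)C(F)(F)F
Why: Saponification, silylation and silyl-ester cleavage: because the five-membered lactone on the secondary oxygen is the thermodynamic sink, the ring switch is not left to an equilibrium but forced by opening 10, capping the carboxylate and the secondary C5–OH with the fast triflate at low temperature (the crowded tertiary C4–OH stays free) and removing only the labile silyl ester with carbonate.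

Step 6
Reactants: 15 (4S,5S)-4-(TBSO)-5-hydroxy-5-[(TBSO)methyl]hept-6-enoic acid
Product: 16 (5S,6S)-5-(TBSO)-6-[(TBSO)methyl]-6-vinyltetrahydro-2H-pyran-2-one (silyloxy group trans to vinyl)
Conditions: DCC, DMAP, CH2Cl2, 0 °C → rt
Reagents that add atoms: none
Why: Steglich-type carbodiimide/DMAP lactonisation; with C5–O capped, only the 6-exo-trig closure onto C4–OH is open, and no stereocentre is touched.

Step 7
Reactants: 16 (5S,6S)-5-(TBSO)-6-[(TBSO)methyl]-6-vinyltetrahydro-2H-pyran-2-one; 7 tert-butyldimethylsilyl chloride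
Product: 19 (1S,5S)-5-(TBSO)-4-[(TBSO)methyl]cyclohex-3-ene-1-carboxylic acid, via silyl ketene acetal 17 (not isolated), via silyl ester 18 (not isolated)
Conditions: LiN(iPr)2, THF, −78 °C; TBSCl, DMPU, −78 → 0 °C; solvent switch to toluene (trace Et3N), 110 °C; K2CO3, MeOH–THF–H2O, rt; cold 0.5 M HCl to pH 4
Reagents that add atoms: tert-butyldimethylsilyl chloride (7), CC(C)(C)[Si](C)(C)Cl (its silyl group is carried only by 17 and 18)
Why: Kinetic deprotonation at C1, the only enolisable position, and O-silylation give the endocyclic silyl ketene acetal 17, whose C1=C7–O–C4–C3=C2 array undergoes a concerted suprafacial [3,3] sigmatropic shift on heating (C1–C2 forms, C4–O breaks) to silyl ester 18, which mild carbonate hydrolysis converts into acid 19. The closest known reaction type is the Ireland–Claisen rearrangement of lactone silyl ketene acetals that carry an alkenyl group on the carbinol carbon, which gives cycloalkenecarboxylic acids. The six-membered carbocycle closes across the 1,4-positions of the heterocycle: the tether excludes a chair, so the axial vinyl group reaches C1 through a boat-like, bicyclo[2.2.2]octene-type array. The new C1 stereocentre is controlled by C4, because the bond can form only on the lactone face that bears the vinyl group; C7 therefore ends on the face that the ring oxygen leaves, and the C5 silyloxy group, trans to vinyl in 16, ends cis to C7, which is the (1S,5S) acid. The step needs O- over C-silylation and rearrangement over ionisation of the tertiary allylic C4–O bond or elimination; DMPU with the silyl chloride favours O-silylation, C6 carries no leaving group, and the base-buffered non-polar medium disfavours ion pairs.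

Step 8
Reactants: 19 (1S,5S)-5-(TBSO)-4-[(TBSO)methyl]cyclohex-3-ene-1-carboxylic acid; 20 1,1'-carbonyldiimidazole; 21 N,O-dimethylhydroxylamine hydrochloride
Product: 23 (1S,5S)-5-(TBSO)-4-[(TBSO)methyl]-N-methoxy-N-methylcyclohex-3-ene-1-carboxamide, via acyl imidazolide 22 (not isolated)
Conditions: CDI, CH2Cl2, rt; then MeNH(OMe)·HCl, rt
Reagents that add atoms: N,O-dimethylhydroxylamine hydrochloride (21), CNOC.Cl; 1,1'-carbonyldiimidazole (20), O=C(n1ccnc1)n1ccnc1 (its imidazolyl group is carried only by 22)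
Why: Weinreb amide synthesis through the acyl imidazolide runs without added base, so the C1–H next to the carbonyl is not disturbed.

Step 9
Reactants: 23 (1S,5S)-5-(TBSO)-4-[(TBSO)methyl]-N-methoxy-N-methylcyclohex-3-ene-1-carboxamide; 24 allylmagnesium bromide
Product: 25 1-[(1S,5S)-5-(TBSO)-4-[(TBSO)methyl]cyclohex-3-en-1-yl]but-3-en-1-one
Conditions: CH2=CHCH2MgBr, THF, −78 °C; cold aq. NH4Cl quench; used without delay
Reagents that add atoms: allylmagnesium bromide (24), C=CC[Mg]Br
Why: Weinreb ketone synthesis: the magnesium chelate of the tetrahedral adduct lasts until the cold buffered quench, which stops over-addition and keeps the β,γ-unsaturated ketone away from any base that would pull the alkene into conjugation or epimerise C1.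

Step 10
Reactants: 25 1-[(1S,5S)-5-(TBSO)-4-[(TBSO)methyl]cyclohex-3-en-1-yl]but-3-en-1-one; 26 dimethyltitanocene Cp2TiMe2
Product: 27 (4S,6S)-6-(TBSO)-1-[(TBSO)methyl]-4-(penta-1,4-dien-2-yl)cyclohex-1-ene
Conditions: Cp2TiMe2, toluene, 70 °C, dark
Reagents that add atoms: dimethyltitanocene (26), C[Ti+2]C.[CH-]1C=CC=C1.[CH-]1C=CC=C1
Why: Petasis methylenation: thermally generated Cp2Ti=CH2 is non-basic and olefinates even readily enolisable ketones through an oxatitanacyclobutane, so the skipped C15=C7–C8–C9=C10 diene should form without conjugation or loss of the C1 configuration.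

Step 11
Reactants: 27 (4S,6S)-6-(TBSO)-1-[(TBSO)methyl]-4-(penta-1,4-dien-2-yl)cyclohex-1-ene
Product: 28 [(4S,6S)-6-(TBSO)-4-(penta-1,4-dien-2-yl)cyclohex-1-en-1-yl]methanol
Conditions: HF·pyridine, pyridine, THF, 0 °C
Reagents that add atoms: none
Why: Rate-selective fluoride desilylation: in buffered HF·pyridine the unhindered primary allylic silyl ether on C14 is cleaved well before the secondary one on C5, which stays on as the only protecting group needed for the endgame.

Step 12
Reactants: 29 (S)-2-methylglycidol; 30 trimethylsulfonium iodide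
Product: 31 (R)-2-methylbut-3-ene-1,2-diol
Conditions: Me3SI, n-BuLi, THF, −15 °C; then 29, −15 °C → rt; H2O quench
Reagents that add atoms: trimethylsulfonium iodide (30), C[S+](C)C.[I-]
Why: One-carbon homologation of a terminal epoxide to an allylic alcohol with excess dimethylsulfonium methylide (attack at the epoxide CH2, then ylide-mediated syn elimination of Me2S); the quaternary centre that becomes C11 is not involved, and the only possible Payne shift is degenerate and returns the same enantiomer, so the S epoxide should give the R diol.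

Step 13
Reactants: 28 [(4S,6S)-6-(TBSO)-4-(penta-1,4-dien-2-yl)cyclohex-1-en-1-yl]methanol; 31 (R)-2-methylbut-3-ene-1,2-diol
Product: 32 (2R,3E)-6-[(1S,5S)-5-(TBSO)-4-(hydroxymethyl)cyclohex-3-en-1-yl]-2-methylhepta-3,6-diene-1,2-diol
Conditions: second-generation Hoveyda–Grubbs catalyst RuCl2(H2IMes)(=CH-C6H4-2-OiPr) (5 mol %), 31 (3 equiv), 1,4-benzoquinone (10 mol %), CH2Cl2, 40 °C
Reagents that add atoms: (R)-2-methylbut-3-ene-1,2-diol (31), C=C[C@@](C)(O)CO
Why: Olefin cross-metathesis between an unhindered terminal alkene and a tertiary vinyl carbinol that hardly homodimerises; the 1,1-disubstituted C7=C15 and trisubstituted C3=C4 alkenes are too hindered to engage, the bulk at C11 enforces the E geometry, and benzoquinone suppresses hydride-induced migration of the skipped diene.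

Step 14
Reactants: 32 (2R,3E)-6-[(1S,5S)-5-(TBSO)-4-(hydroxymethyl)cyclohex-3-en-1-yl]-2-methylhepta-3,6-diene-1,2-diol; 33 isobutyryl chloride
Product: 34 [(4S,6S)-6-(TBSO)-4-[(4E,6R)-6-hydroxy-6-methyl-7-(2-methylpropanoyloxy)hepta-1,4-dien-2-yl]cyclohex-1-en-1-yl]methyl 2-methylpropanoate
Conditions: iPrCOCl (2.4 equiv), pyridine, DMAP (cat.), CH2Cl2, 0 °C
Reagents that add atoms: isobutyryl chloride (33), CC(C)C(=O)Cl
Why: Pyridine/DMAP acylation esterifies both primary alcohols (O12 and O14) in one operation; the tertiary C11–OH is too hindered to react and O5 is still silylated, so no primary-versus-secondary discrimination is asked of the reagent.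

Step 15
Reactants: 34 [(4S,6S)-6-(TBSO)-4-[(4E,6R)-6-hydroxy-6-methyl-7-(2-methylpropanoyloxy)hepta-1,4-dien-2-yl]cyclohex-1-en-1-yl]methyl 2-methylpropanoate
Product: 35 [(4S,6S)-6-hydroxy-4-[(4E,6R)-6-hydroxy-6-methyl-7-(2-methylpropanoyloxy)hepta-1,4-dien-2-yl]cyclohex-1-en-1-yl]methyl 2-methylpropanoate (target)
Conditions: HF·pyridine, pyridine, THF, 0 °C → rt
Reagents that add atoms: none
Why: Fluoride desilylation in a buffered, slightly acidic medium never generates the C5 alkoxide that would trigger acyl migration from O14 to O5 or ester cleavage, and the tertiary allylic alcohol tolerates it.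

Compound list
1 | (S)-5-oxotetrahydrofuran-2-carboxylic acid | O=C1CC[C@@H](C(=O)O)O1 | starting material
2 | oxalyl chloride | O=C(Cl)C(=O)Cl | starting material
3 | (S)-5-oxotetrahydrofuran-2-carbonyl chloride | O=C1CC[C@@H](C(=O)Cl)O1 | intermediate
4 | tris(trimethylsilyloxy)ethylene | C[Si](C)(C)OC=C(O[Si](C)(C)C)O[Si](C)(C)C | starting material
5 | trimethylsilyl 3-oxo-3-[(2S)-5-oxotetrahydrofuran-2-yl]-2-(trimethylsilyloxy)propanoate (both epimers at the new carbon) | O=C1CC[C@@H](C(=O)C(O[Si](C)(C)C)C(=O)O[Si](C)(C)C)O1 | intermediate (not isolated)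
6 | (S)-5-(2-hydroxyacetyl)dihydrofuran-2(3H)-one | O=C1CC[C@@H](C(=O)CO)O1 | intermediate
7 | tert-butyldimethylsilyl chloride | CC(C)(C)[Si](C)(C)Cl | starting material
8 | (S)-5-[2-(TBSO)acetyl]dihydrofuran-2(3H)-one | O=C1CC[C@@H](C(=O)CO[Si](C)(C)C(C)(C)C)O1 | intermediate
9 | vinylmagnesium bromide | C=C[Mg]Br | starting material
10 | (5S)-5-[(2S)-1-(TBSO)-2-hydroxybut-3-en-2-yl]dihydrofuran-2(3H)-one | O=C1CC[C@@H]([C@@](O)(CO[Si](C)(C)C(C)(C)C)C=C)O1 | intermediate
11 | lithium hydroxide | [Li+].[OH-] | starting material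
12 | tert-butyldimethylsilyl trifluoromethanesulfonate | CC(C)(C)[Si](C)(C)OS(=O)(=O)C(F)(F)F | starting material
13 | lithium (4S,5S)-4,5-dihydroxy-5-[(TBSO)methyl]hept-6-enoate | [Li+].[O-]C(=O)CC[C@H](O)[C@@](O)(CO[Si](C)(C)C(C)(C)C)C=C | intermediate (not isolated)
14 | TBS (4S,5S)-4-(TBSO)-5-hydroxy-5-[(TBSO)methyl]hept-6-enoate | CC(C)(C)[Si](C)(C)OC(=O)CC[C@H](O[Si](C)(C)C(C)(C)C)[C@@](O)(CO[Si](C)(C)C(C)(C)C)C=C | intermediate (not isolated)
15 | (4S,5S)-4-(TBSO)-5-hydroxy-5-[(TBSO)methyl]hept-6-enoic acid | OC(=O)CC[C@H](O[Si](C)(C)C(C)(C)C)[C@@](O)(CO[Si](C)(C)C(C)(C)C)C=C | intermediate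
16 | (5S,6S)-5-(TBSO)-6-[(TBSO)methyl]-6-vinyltetrahydro-2H-pyran-2-one | O=C1CC[C@H](O[Si](C)(C)C(C)(C)C)[C@@](CO[Si](C)(C)C(C)(C)C)(C=C)O1 | intermediate (key-step precursor)
17 | (2S,3S)-3,6-bis(TBSO)-2-[(TBSO)methyl]-2-vinyl-3,4-dihydro-2H-pyran | CC(C)(C)[Si](C)(C)OC1=CC[C@H](O[Si](C)(C)C(C)(C)C)[C@@](CO[Si](C)(C)C(C)(C)C)(C=C)O1 | intermediate (not isolated)
18 | TBS (1S,5S)-5-(TBSO)-4-[(TBSO)methyl]cyclohex-3-ene-1-carboxylate | CC(C)(C)[Si](C)(C)OC(=O)[C@H]1CC=C(CO[Si](C)(C)C(C)(C)C)[C@@H](O[Si](C)(C)C(C)(C)C)C1 | intermediate (not isolated)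
19 | (1S,5S)-5-(TBSO)-4-[(TBSO)methyl]cyclohex-3-ene-1-carboxylic acid | OC(=O)[C@H]1CC=C(CO[Si](C)(C)C(C)(C)C)[C@@H](O[Si](C)(C)C(C)(C)C)C1 | intermediate (key-step product)
20 | 1,1'-carbonyldiimidazole | O=C(n1ccnc1)n1ccnc1 | starting material
21 | N,O-dimethylhydroxylamine hydrochloride | CNOC.Cl | starting material
22 | [(1S,5S)-5-(TBSO)-4-[(TBSO)methyl]cyclohex-3-en-1-yl](imidazol-1-yl)methanone | O=C([C@H]1CC=C(CO[Si](C)(C)C(C)(C)C)[C@@H](O[Si](C)(C)C(C)(C)C)C1)n2ccnc2 | intermediate (not isolated)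
23 | (1S,5S)-5-(TBSO)-4-[(TBSO)methyl]-N-methoxy-N-methylcyclohex-3-ene-1-carboxamide | CON(C)C(=O)[C@H]1CC=C(CO[Si](C)(C)C(C)(C)C)[C@@H](O[Si](C)(C)C(C)(C)C)C1 | intermediate
24 | allylmagnesium bromide | C=CC[Mg]Br | starting material
25 | 1-[(1S,5S)-5-(TBSO)-4-[(TBSO)methyl]cyclohex-3-en-1-yl]but-3-en-1-one | C=CCC(=O)[C@H]1CC=C(CO[Si](C)(C)C(C)(C)C)[C@@H](O[Si](C)(C)C(C)(C)C)C1 | intermediate
26 | dimethyltitanocene Cp2TiMe2 | C[Ti+2]C.[CH-]1C=CC=C1.[CH-]1C=CC=C1 | starting material
27 | (4S,6S)-6-(TBSO)-1-[(TBSO)methyl]-4-(penta-1,4-dien-2-yl)cyclohex-1-ene | C=CCC(=C)[C@H]1CC=C(CO[Si](C)(C)C(C)(C)C)[C@@H](O[Si](C)(C)C(C)(C)C)C1 | intermediate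
28 | [(4S,6S)-6-(TBSO)-4-(penta-1,4-dien-2-yl)cyclohex-1-en-1-yl]methanol | C=CCC(=C)[C@H]1CC=C(CO)[C@@H](O[Si](C)(C)C(C)(C)C)C1 | intermediate
29 | (S)-2-methylglycidol, [(2S)-2-methyloxiran-2-yl]methanol | C[C@@]1(CO1)CO | starting material
30 | trimethylsulfonium iodide | C[S+](C)C.[I-] | starting material
31 | (R)-2-methylbut-3-ene-1,2-diol | C=C[C@@](C)(O)CO | intermediate
32 | (2R,3E)-6-[(1S,5S)-5-(TBSO)-4-(hydroxymethyl)cyclohex-3-en-1-yl]-2-methylhepta-3,6-diene-1,2-diol | C=C(C/C=C/[C@@](C)(O)CO)[C@H]1CC=C(CO)[C@@H](O[Si](C)(C)C(C)(C)C)C1 | intermediate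
33 | isobutyryl chloride | CC(C)C(=O)Cl | starting material
34 | C5-O-TBS ether of the target (both isobutyrates in place) | C=C(C/C=C/[C@@](C)(O)COC(=O)C(C)C)[C@H]1CC=C(COC(=O)C(C)C)[C@@H](O[Si](C)(C)C(C)(C)C)C1 | intermediate
35 | CNP0599657.1 | C=C(C/C=C/[C@@](C)(O)COC(=O)C(C)C)[C@H]1CC=C(COC(=O)C(C)C)[C@@H](O)C1 | target

Total step count: 15. Longest linear sequence: 14 (steps 1–11 and 13–15; step 12 is the one-step side branch).

Steps most likely to fail

1. Step 7. The boat-type shift may be too slow at the crowded quaternary C4. Ionisation of the tertiary allylic C4–O bond, hydrolysis of the ketene acetal or C-silylation could then take over. The fallback closes the ring at C3=C4 by metathesis instead of at C1–C2 and sets C1 with an auxiliary. It sets out from ketone 8 and comes back at acid 19. Takai–Lombardo methylenation (Zn, CH2Br2, TiCl4), which spares lactones, would give the methylene lactone F1. Opening as in step 5 (LiOH; TBSOTf, 2,6-lutidine; K2CO3, MeOH) would lead through the lithium hydroxy carboxylate F2 and the bis-silylated silyl ester F3 to the hexenoic acid F4. DCC/DMAP acylation of (S)-4-benzyloxazolidin-2-one would give the imide F5. Evans alkylation (NaN(SiMe3)2, allyl iodide, THF, −78 °C) on the enolate face away from the benzyl group would set C1 in the allylated imide F6. Ring-closing metathesis (second-generation Grubbs catalyst RuCl2(PCy3)(H2IMes)(=CHPh), CH2Cl2, 40 °C) would close the cyclohexene imide F7, and LiOH/H2O2 would release 19.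

2. Step 4. Facial selectivity at the ketone may be poor, or enolisation toward C5 may erode the purchased stereocentre. The fallback sets C4 by reagent-controlled oxygen delivery and C5 by an invertive lactonisation. It sets out from vinylmagnesium bromide 9 and comes back at 10. CuI-catalysed anti-carbomagnesiation of propargyl alcohol with 9, followed by iodinolysis in the same flask, would give the iodo dienol F8. Negishi coupling with (3-ethoxy-3-oxopropyl)zinc bromide and Pd(PPh3)4, with retention of geometry, would give the dienol ester F9. Sharpless asymmetric epoxidation of its allylic-alcohol alkene (Ti(OiPr)4, L-(+)-diisopropyl tartrate, t-BuOOH, 4 Å sieves, CH2Cl2, −20 °C) would give the epoxy alcohol F10, and TBSCl/imidazole would give the silyl ether F11. LiOH would give the lithium epoxy carboxylate F12. On gentle warming near neutral pH this should open the epoxide at the secondary carbon C5 (5-exo, inversion) and deliver 10.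

3. Step 5. Relactonisation to the five-membered ring may outrun silylation of the hindered C5–OH, or the tertiary C4–OH may be silylated as well. The fallback parks the acyl group as an amide that does not close back readily and makes the six-membered ring at the lactol level. It sets out from 10 and comes back at 16. Aminolysis with 21 and iPrMgCl (THF, −20 °C) would give the dihydroxy Weinreb amide F13. TBSOTf (1.1 equiv)/2,6-lutidine at −78 °C would give the C5 silyl ether F14. Reduction with iBu2AlH (THF, −78 °C) would give, after work-up, the six-membered lactol F15 (ring tautomer of the δ-hydroxy aldehyde). TEMPO/PhI(OAc)2 oxidation would give 16.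

Further compounds
F1 | step 7 | (S)-5-[3-(TBSO)prop-1-en-2-yl]dihydrofuran-2(3H)-one | O=C1CC[C@@H](C(=C)CO[Si](C)(C)C(C)(C)C)O1
F2 | step 7 | lithium (S)-4-hydroxy-5-[(TBSO)methyl]hex-5-enoate | [Li+].[O-]C(=O)CC[C@H](O)C(=C)CO[Si](C)(C)C(C)(C)C
F3 | step 7 | TBS (S)-4-(TBSO)-5-[(TBSO)methyl]hex-5-enoate | CC(C)(C)[Si](C)(C)OC(=O)CC[C@H](O[Si](C)(C)C(C)(C)C)C(=C)CO[Si](C)(C)C(C)(C)C
F4 | step 7 | (S)-4-(TBSO)-5-[(TBSO)methyl]hex-5-enoic acid | OC(=O)CC[C@H](O[Si](C)(C)C(C)(C)C)C(=C)CO[Si](C)(C)C(C)(C)C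
F5 | step 7 | (S)-4-benzyl-3-[(S)-4-(TBSO)-5-[(TBSO)methyl]hex-5-enoyl]oxazolidin-2-one | O=C(CC[C@H](O[Si](C)(C)C(C)(C)C)C(=C)CO[Si](C)(C)C(C)(C)C)N1[C@@H](Cc2ccccc2)COC1=O
F6 | step 7 | (S)-4-benzyl-3-[(2S,4S)-2-allyl-4-(TBSO)-5-[(TBSO)methyl]hex-5-enoyl]oxazolidin-2-one | O=C([C@@H](CC=C)C[C@H](O[Si](C)(C)C(C)(C)C)C(=C)CO[Si](C)(C)C(C)(C)C)N1[C@@H](Cc2ccccc2)COC1=O
F7 | step 7 | (S)-4-benzyl-3-[(1S,5S)-5-(TBSO)-4-[(TBSO)methyl]cyclohex-3-ene-1-carbonyl]oxazolidin-2-one | O=C([C@H]1CC=C(CO[Si](C)(C)C(C)(C)C)[C@@H](O[Si](C)(C)C(C)(C)C)C1)N2[C@@H](Cc3ccccc3)COC2=O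
F8 | step 4 | (Z)-2-(iodomethylidene)but-3-en-1-ol | OC/C(C=C)=C\I
F9 | step 4 | ethyl (4Z)-5-(hydroxymethyl)hepta-4,6-dienoate | CCOC(=O)CC/C=C(\CO)C=C
F10 | step 4 | ethyl 3-[(2R,3S)-3-ethenyl-3-(hydroxymethyl)oxiran-2-yl]propanoate | CCOC(=O)CC[C@H]1O[C@]1(CO)C=C
F11 | step 4 | ethyl 3-[(2R,3S)-3-ethenyl-3-[(TBSO)methyl]oxiran-2-yl]propanoate | CCOC(=O)CC[C@H]1O[C@]1(CO[Si](C)(C)C(C)(C)C)C=C
F12 | step 4 | lithium 3-[(2R,3S)-3-ethenyl-3-[(TBSO)methyl]oxiran-2-yl]propanoate | [Li+].[O-]C(=O)CC[C@H]1O[C@]1(CO[Si](C)(C)C(C)(C)C)C=C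
F13 | step 5 | (4S,5S)-4,5-dihydroxy-5-[(TBSO)methyl]-N-methoxy-N-methylhept-6-enamide | CON(C)C(=O)CC[C@H](O)[C@@](O)(CO[Si](C)(C)C(C)(C)C)C=C
F14 | step 5 | (4S,5S)-4-(TBSO)-5-hydroxy-5-[(TBSO)methyl]-N-methoxy-N-methylhept-6-enamide | CON(C)C(=O)CC[C@H](O[Si](C)(C)C(C)(C)C)[C@@](O)(CO[Si](C)(C)C(C)(C)C)C=C
F15 | step 5 | (5S,6S)-5-(TBSO)-6-[(TBSO)methyl]-6-vinyltetrahydro-2H-pyran-2-ol (both anomers) | OC1CC[C@H](O[Si](C)(C)C(C)(C)C)[C@@](CO[Si](C)(C)C(C)(C)C)(C=C)O1
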